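**Plan**

1. Oxane numbering of the target: O1, C2 (methyl, side chain), C3 (CHBr), C4, C5, C6 (methyl, vinyl). The retrosynthesis cuts the vinyl C=C (Wittig on a C6 aldehyde), then the side-chain CH2–CH2 bond (Wittig and hydrogenation between a C2 aldehyde and a bicyclic phosphonium salt), then the ring bond C5–C6.
2. Enabling feature: the carbonyl carbon on C6 and the CH2O carbon on C2 lie cis across O1, so they can be tied as a 1,4-dioxan-2-one. Its enolate carbon (future C6, between O1 and C=O) is alkylated by the primary bromide of the C3–C4–C5 arm, which closes the oxane as a 3,9-dioxabicyclo[3.3.1]nonan-2-one.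
3. The lactone bridge forces the cis relation of future vinyl and future side chain at the two tetrasubstituted ether carbons; it is opened afterwards and its two ends become the vinyl group and the first side-chain carbon.
4. Ring order: the 7-oxabicyclo[2.2.1]heptane first (Diels–Alder, fragment 1); in fragment 2 the temporary dioxanone, then the oxane (key step); then lactone opening, union of the fragments, vinyl last.
5. Stereochemistry: the bicycle from the exo Diels–Alder adduct, quinine desymmetrization of the meso anhydride and epimerization to the 2-endo/3-exo pattern; C2 and C3 from Sharpless epoxidation (L-(+)-diethyl tartrate) and anti opening by bromide; C6 from the lactone tether.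

Key step: step 16

Assumption: quinine is taken to open the meso anhydride 4 in the sense known for bicyclic meso anhydrides; if the sense were opposite, quinidine would be used in its place.
Remark: glyoxylic acid chloride 4-methylbenzenesulfonylhydrazone is treated as a stock reagent.

**Route**

Step 1
Reactants: 1 2,5-dimethylfuran; 2 maleic anhydride
Product: 3 exo-1,4-dimethyl-7-oxabicyclo[2.2.1]hept-5-ene-2,3-dicarboxylic anhydride (meso)
Conditions: Et2O, rt
Reagents that add atoms: none
Why: Diels–Alder reaction; the reversible addition should funnel into the crystalline exo adduct, which places both carbonyl carbons syn to the oxygen bridge and both methyl groups at the bridgeheads.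

Step 2
Reactants: 3 exo-1,4-dimethyl-7-oxabicyclo[2.2.1]hept-5-ene-2,3-dicarboxylic anhydride
Product: 4 exo-1,4-dimethyl-7-oxabicyclo[2.2.1]heptane-2,3-dicarboxylic anhydride (meso)
Conditions: H2 (1 atm), Pd/C, EtOAc, rt
Reagents that add atoms: none
Why: Catalytic hydrogenation of the strained alkene should be fast and removes the retro-Diels–Alder pathway; no stereocentre is created.

Step 3
Reactants: 4 exo-1,4-dimethyl-7-oxabicyclo[2.2.1]heptane-2,3-dicarboxylic anhydride
Product: 5 (1S,2R,3S,4R)-3-(methoxycarbonyl)-1,4-dimethyl-7-oxabicyclo[2.2.1]heptane-2-carboxylic acid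
Conditions: quinine (1.1 equiv), MeOH (3 equiv), toluene, −55 °C
Reagents that add atoms: methanol, CO
Why: Alkaloid-mediated desymmetrizing methanolysis of a meso anhydride; the chiral amine should select one enantiotopic carbonyl and so fix the absolute configuration of all four ring stereocentres.

Step 4
Reactants: 5 (1S,2R,3S,4R)-3-(methoxycarbonyl)-1,4-dimethyl-7-oxabicyclo[2.2.1]heptane-2-carboxylic acid
Product: 7 (1S,2R,3R,4R)-3-(methoxycarbonyl)-1,4-dimethyl-7-oxabicyclo[2.2.1]heptane-2-carboxylic acid, via carboxylate enolate dianion 6 (not isolated)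
Conditions: LiN(i-Pr)2 (2.5 equiv), THF, −78 → −20 °C; AcOH, −78 °C
Reagents that add atoms: none
Why: Epimerization through the ester enolate: protonation from the open exo face should place the ester endo (trans to the exo acid, also the less eclipsed isomer), and the low temperature excludes ester–acid scrambling through the meso anhydride.

Step 5
Reactants: 7 (1S,2R,3R,4R)-3-(methoxycarbonyl)-1,4-dimethyl-7-oxabicyclo[2.2.1]heptane-2-carboxylic acid
Product: 8 methyl (1R,2R,3S,4S)-3-(hydroxymethyl)-1,4-dimethyl-7-oxabicyclo[2.2.1]heptane-2-carboxylate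
Conditions: BH3·SMe2, THF, 0 °C → rt; MeOH
Reagents that add atoms: none
Why: Chemoselective borane reduction of the carboxylic acid beside the methyl ester; the trans arrangement should prevent lactonization.

Step 6
Reactants: 8 methyl (1R,2R,3S,4S)-3-(hydroxymethyl)-1,4-dimethyl-7-oxabicyclo[2.2.1]heptane-2-carboxylate
Product: 9 methyl (1R,2R,3S,4S)-1,4-dimethyl-3-[(tosyloxy)methyl]-7-oxabicyclo[2.2.1]heptane-2-carboxylate
Conditions: TsCl, pyridine, CH2Cl2, 0 °C → rt
Reagents that add atoms: 4-methylbenzenesulfonyl chloride, Cc1ccc(cc1)S(Cl)(=O)=O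
Why: Sulfonylation of the primary alcohol, to prepare its reduction to the exo methyl group.

Step 7
Reactants: 9 methyl (1R,2R,3S,4S)-1,4-dimethyl-3-[(tosyloxy)methyl]-7-oxabicyclo[2.2.1]heptane-2-carboxylate
Product: 10 [(1R,2S,3R,4S)-1,3,4-trimethyl-7-oxabicyclo[2.2.1]heptan-2-yl]methanol
Conditions: LiEt3BH (5 equiv), THF, 0 °C → reflux
Reagents that add atoms: none
Why: Hydride displacement (SN2) of the primary tosylate should give the exo methyl group, and the same reagent reduces the ester to the endo hydroxymethyl group.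

Step 8
Reactants: 10 [(1R,2S,3R,4S)-1,3,4-trimethyl-7-oxabicyclo[2.2.1]heptan-2-yl]methanol
Product: 11 (1R,2R,3R,4S)-2-(iodomethyl)-1,3,4-trimethyl-7-oxabicyclo[2.2.1]heptane
Conditions: I2, PPh3, imidazole, CH2Cl2, 0 °C → rt
Reagents that add atoms: iodine, II
Why: Appel-type iodination of a primary alcohol; no stereocentre is involved.

Step 9
Reactants: 11 (1R,2R,3R,4S)-2-(iodomethyl)-1,3,4-trimethyl-7-oxabicyclo[2.2.1]heptane
Product: 12 {[(1R,2R,3R,4S)-1,3,4-trimethyl-7-oxabicyclo[2.2.1]heptan-2-yl]methyl}(triphenyl)phosphonium iodide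
Conditions: PPh3, MeCN, reflux
Reagents that add atoms: triphenylphosphine, c1ccc(cc1)P(c1ccccc1)c1ccccc1
Why: SN2 quaternization of triphenylphosphine by the primary iodide; prolonged heating should overcome the β-branching.

Step 10
Reactants: 13 5-bromo-2-methylpent-2-ene
Product: 14 (2E)-5-bromo-2-methylpent-2-en-1-ol
Conditions: SeO2 (0.5 equiv), t-BuOOH, CH2Cl2, rt
Reagents that add atoms: tert-butyl hydroperoxide, CC(C)(C)OO (oxygen atom, relayed by the SeO2 catalyst)
Why: SeO2 allylic oxidation (ene reaction, then 2,3-sigmatropic shift) is known to take the methyl group trans to the chain of a trisubstituted alkene, so the (E)-allylic alcohol should result.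

Step 11
Reactants: 14 (2E)-5-bromo-2-methylpent-2-en-1-ol
Product: 15 [(2S,3S)-3-(2-bromoethyl)-2-methyloxiran-2-yl]methanol
Conditions: Ti(OiPr)4 (10 mol %), L-(+)-diethyl tartrate (12 mol %), t-BuOOH, 4 Å molecular sieves, CH2Cl2, −20 °C
Reagents that add atoms: tert-butyl hydroperoxide, CC(C)(C)OO
Why: Sharpless asymmetric epoxidation of an (E)-2-methyl allylic alcohol; the L-(+)-tartrate complex should deliver oxygen to the face that gives the (2S,3S)-epoxide, which sets both future oxane centres C2 and C3 (C3 still to be inverted).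

Step 12
Reactants: 15 [(2S,3S)-3-(2-bromoethyl)-2-methyloxiran-2-yl]methanol
Product: 16 (2S,3R)-3,5-dibromo-2-methylpentane-1,2-diol
Conditions: Ti(OiPr)4 (1.5 equiv), Et2NH2Br (1.5 equiv), CH2Cl2, rt
Reagents that add atoms: diethylammonium bromide, CC[NH2+]CC.[Br-]
Why: Titanium-mediated opening of a 2,3-epoxy alcohol: within the titanium alkoxide chelate bromide should attack the distal secondary carbon (SN2, inversion), giving the anti bromohydrin with the tertiary hydroxyl intact.

Step 13
Reactants: 16 (2S,3R)-3,5-dibromo-2-methylpentane-1,2-diol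
Product: 18 (2S,3R)-3,5-dibromo-2-hydroxy-2-methylpentyl diazoacetate, via tosylhydrazone ester 17 (not isolated)
Conditions: TsNHN=CHCOCl, PhNMe2, CH2Cl2, 0 °C; then Et3N
Reagents that add atoms: glyoxylic acid chloride 4-methylbenzenesulfonylhydrazone, O=C(Cl)C=NNS(=O)(=O)c1ccc(C)cc1
Why: Selective acylation of the primary hydroxyl, then base-induced loss of sulfinate from the tosylhydrazone (Bamford–Stevens-type diazo formation); the tertiary hydroxyl is too hindered to be acylated.

Step 14
Reactants: 18 (2S,3R)-3,5-dibromo-2-hydroxy-2-methylpentyl diazoacetate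
Product: 19 (5S)-5-[(1R)-1,3-dibromopropyl]-5-methyl-1,4-dioxan-2-one
Conditions: Rh2(OAc)4 (1 mol %), CH2Cl2, rt, slow addition
Reagents that add atoms: none
Why: Intramolecular O–H insertion of a dirhodium carbenoid; the six-membered mode should be fast even for the hindered tertiary hydroxyl, is neutral (no epoxide formation from the bromohydrin) and retains the carbinol configuration.

Step 15
Reactants: 19 (5S)-5-[(1R)-1,3-dibromopropyl]-5-methyl-1,4-dioxan-2-one
Product: 21 (5S)-5-[(1R)-1,3-dibromopropyl]-3,5-dimethyl-1,4-dioxan-2-one (both C3 epimers), via lithium enolate 20 (not isolated)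
Conditions: LiN(SiMe3)2 (1.05 equiv), THF, −78 °C; MeI (5 equiv), −78 °C
Reagents that add atoms: iodomethane, CI
Why: Lactone enolate alkylation; at −78 °C iodomethane should trap the enolate faster than it can reach the primary bromide, and the new centre need not be controlled because step 16 planarizes it again.

Step 16
Reactants: 21 (5S)-5-[(1R)-1,3-dibromopropyl]-3,5-dimethyl-1,4-dioxan-2-one
Product: 23 (1S,5S,6R)-6-bromo-1,5-dimethyl-3,9-dioxabicyclo[3.3.1]nonan-2-one, via potassium enolate 22 (not isolated)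
Conditions: KN(SiMe3)2 (1.1 equiv), THF–DMPU, −78 → −20 °C
Reagents that add atoms: none
Why: The base removes the only acidic proton, at the dioxanone carbon between the ring oxygen and the lactone carbonyl, and the enolate (geometry fixed by the ring) displaces the primary bromide of the axial three-carbon arm in an intramolecular SN2 reaction. The closest known reaction type is the intramolecular α-alkylation of ester and lactone enolates, as in the closure of bicyclo[3.3.1]nonan-2-ones from 4-(3-halopropyl)cyclohexanone enolates. The oxane ring closes in the 6-exo-tet mode and the product is a 3,9-dioxabicyclo[3.3.1]nonan-2-one. The new tetrasubstituted centre (C6 of the target) is controlled by the lactone tether: arm and lactone bridge hang from the same carbon, so the enolate can only be reached on the face that leaves the carbonyl carbon cis to the CH2O carbon (future vinyl cis to future side chain), and both epimers of 21 converge on the same enolate. The step needs C- over O-alkylation and reaction at the primary and not the secondary bromide; the six-membered transition state (against an eight-membered ring for O-alkylation and a four-membered ring for attack at CHBr) and the low temperature should secure both.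

Step 17
Reactants: 23 (1S,5S,6R)-6-bromo-1,5-dimethyl-3,9-dioxabicyclo[3.3.1]nonan-2-one
Product: 25 methyl (2S,5R,6S)-5-bromo-6-(hydroxymethyl)-2,6-dimethyloxane-2-carboxylate, via lithium carboxylate 24 (not isolated)
Conditions: LiOH, THF–H2O, rt; then MeI, DMF, rt
Reagents that add atoms: lithium hydroxide, [Li+].[OH-]; iodomethane, CI
Why: Saponification should open the bridged lactone irreversibly as the carboxylate, and SN2 methylation of the carboxylate gives the ester without an acid that could relactonize it.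

Step 18
Reactants: 25 methyl (2S,5R,6S)-5-bromo-6-(hydroxymethyl)-2,6-dimethyloxane-2-carboxylate
Product: 26 methyl (2S,5R,6S)-5-bromo-6-formyl-2,6-dimethyloxane-2-carboxylate
Conditions: Dess–Martin periodinane, CH2Cl2, rt
Reagents that add atoms: none
Why: Dess–Martin oxidation of the neopentyl-type primary alcohol to a non-enolizable aldehyde; removing the hydroxyl also rules out relactonization.

Step 19
Reactants: 12 {[(1R,2R,3R,4S)-1,3,4-trimethyl-7-oxabicyclo[2.2.1]heptan-2-yl]methyl}(triphenyl)phosphonium iodide; 26 methyl (2S,5R,6S)-5-bromo-6-formyl-2,6-dimethyloxane-2-carboxylate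
Product: 28 methyl (2S,5R,6S)-5-bromo-2,6-dimethyl-6-{(Z)-2-[(1R,2R,3R,4S)-1,3,4-trimethyl-7-oxabicyclo[2.2.1]heptan-2-yl]ethenyl}oxane-2-carboxylate, via phosphorus ylide 27 (not isolated)
Conditions: 12, KN(SiMe3)2, THF, −78 → 0 °C; then 26, −78 °C → rt
Reagents that add atoms: none
Why: Wittig reaction of a non-stabilized ylide, which should attack the aldehyde far faster than the hindered ester; the alkene geometry (expected Z) is irrelevant because the double bond is hydrogenated next.

Step 20
Reactants: 28 methyl (2S,5R,6S)-5-bromo-2,6-dimethyl-6-{(Z)-2-[(1R,2R,3R,4S)-1,3,4-trimethyl-7-oxabicyclo[2.2.1]heptan-2-yl]ethenyl}oxane-2-carboxylate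
Product: 29 methyl (2S,5R,6S)-5-bromo-2,6-dimethyl-6-{2-[(1R,2R,3R,4S)-1,3,4-trimethyl-7-oxabicyclo[2.2.1]heptan-2-yl]ethyl}oxane-2-carboxylate
Conditions: H2 (1 atm), [Ir(cod)(PCy3)(py)]PF6 (5 mol %), CH2Cl2, rt
Reagents that add atoms: none
Why: Homogeneous iridium-catalysed hydrogenation should reduce the hindered disubstituted alkene without hydrogenolysis of the secondary C–Br bond; it is placed before the vinyl group exists.

Step 21
Reactants: 29 methyl (2S,5R,6S)-5-bromo-2,6-dimethyl-6-{2-[(1R,2R,3R,4S)-1,3,4-trimethyl-7-oxabicyclo[2.2.1]heptan-2-yl]ethyl}oxane-2-carboxylate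
Product: 30 (2S,5R,6S)-5-bromo-2,6-dimethyl-6-{2-[(1R,2R,3R,4S)-1,3,4-trimethyl-7-oxabicyclo[2.2.1]heptan-2-yl]ethyl}oxane-2-carbaldehyde
Conditions: i-Bu2AlH, CH2Cl2, −78 °C
Reagents that add atoms: none
Why: Partial reduction of an α-alkoxy ester, which at −78 °C should stop at the aldehyde oxidation level.

Step 22
Reactants: 30 (2S,5R,6S)-5-bromo-2,6-dimethyl-6-{2-[(1R,2R,3R,4S)-1,3,4-trimethyl-7-oxabicyclo[2.2.1]heptan-2-yl]ethyl}oxane-2-carbaldehyde
Product: 31 dactylopyranoid, (2S,3R,6S)-3-bromo-6-ethenyl-2,6-dimethyl-2-{2-[(1R,2R,3R,4S)-1,3,4-trimethyl-7-oxabicyclo[2.2.1]heptan-2-yl]ethyl}oxane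
Conditions: Ph3PCH3Br, KOtBu, THF, 0 °C → rt
Reagents that add atoms: methyltriphenylphosphonium bromide, C[P+](c1ccccc1)(c1ccccc1)c1ccccc1.[Br-]
Why: Wittig methylenation of the non-enolizable α-alkoxy aldehyde should give the vinyl group at the quaternary ether carbon without touching any stereocentre.

**Compound list**

1 | 2,5-dimethylfuran | Cc1ccc(C)o1 | starting material
2 | maleic anhydride | O=C1OC(=O)C=C1 | starting material
3 | exo-1,4-dimethyl-7-oxabicyclo[2.2.1]hept-5-ene-2,3-dicarboxylic anhydride (meso) | O=C3[C@H]1[C@@H](C(=O)O3)[C@]2(C)C=C[C@@]1(C)O2 | intermediate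
4 | exo-1,4-dimethyl-7-oxabicyclo[2.2.1]heptane-2,3-dicarboxylic anhydride (meso) | O=C3[C@H]1[C@@H](C(=O)O3)[C@]2(C)CC[C@@]1(C)O2 | intermediate
5 | (1S,2R,3S,4R)-3-(methoxycarbonyl)-1,4-dimethyl-7-oxabicyclo[2.2.1]heptane-2-carboxylic acid (both carbonyl groups exo) | COC(=O)[C@H]1[C@@H](C(=O)O)[C@]2(C)CC[C@@]1(C)O2 | intermediate
6 | dilithium carboxylate ester enolate of 5 | [Li+].[Li+].COC([O-])=C1[C@@H](C([O-])=O)[C@]2(C)CC[C@@]1(C)O2 | intermediate (not isolated)
7 | (1S,2R,3R,4R)-3-(methoxycarbonyl)-1,4-dimethyl-7-oxabicyclo[2.2.1]heptane-2-carboxylic acid (acid exo, ester endo) | COC(=O)[C@@H]1[C@@H](C(=O)O)[C@]2(C)CC[C@@]1(C)O2 | intermediate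
8 | methyl (1R,2R,3S,4S)-3-(hydroxymethyl)-1,4-dimethyl-7-oxabicyclo[2.2.1]heptane-2-carboxylate | COC(=O)[C@@H]1[C@@H](CO)[C@]2(C)CC[C@@]1(C)O2 | intermediate
9 | methyl (1R,2R,3S,4S)-1,4-dimethyl-3-[(tosyloxy)methyl]-7-oxabicyclo[2.2.1]heptane-2-carboxylate | COC(=O)[C@@H]1[C@@H](COS(=O)(=O)c3ccc(C)cc3)[C@]2(C)CC[C@@]1(C)O2 | intermediate
10 | [(1R,2S,3R,4S)-1,3,4-trimethyl-7-oxabicyclo[2.2.1]heptan-2-yl]methanol (CH2OH endo, 3-methyl exo) | OC[C@@H]1[C@@H](C)[C@]2(C)CC[C@@]1(C)O2 | intermediate
11 | (1R,2R,3R,4S)-2-(iodomethyl)-1,3,4-trimethyl-7-oxabicyclo[2.2.1]heptane | IC[C@@H]1[C@@H](C)[C@]2(C)CC[C@@]1(C)O2 | intermediate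
12 | {[(1R,2R,3R,4S)-1,3,4-trimethyl-7-oxabicyclo[2.2.1]heptan-2-yl]methyl}(triphenyl)phosphonium iodide | [I-].c1ccc(cc1)[P+](c1ccccc1)(c1ccccc1)C[C@@H]1[C@@H](C)[C@]2(C)CC[C@@]1(C)O2 | intermediate
13 | 5-bromo-2-methylpent-2-ene | CC(C)=CCCBr | starting material
14 | (2E)-5-bromo-2-methylpent-2-en-1-ol | OC/C(C)=C/CCBr | intermediate
15 | [(2S,3S)-3-(2-bromoethyl)-2-methyloxiran-2-yl]methanol | BrCC[C@@H]1O[C@@]1(C)CO | intermediate
16 | (2S,3R)-3,5-dibromo-2-methylpentane-1,2-diol | BrCC[C@@H](Br)[C@](C)(CO)O | intermediate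
17 | (2S,3R)-3,5-dibromo-2-hydroxy-2-methylpentyl [2-(4-methylbenzenesulfonyl)hydrazinylidene]acetate | BrCC[C@@H](Br)[C@](C)(COC(=O)C=NNS(=O)(=O)c1ccc(C)cc1)O | intermediate (not isolated)
18 | (2S,3R)-3,5-dibromo-2-hydroxy-2-methylpentyl diazoacetate | BrCC[C@@H](Br)[C@](C)(COC(=O)C=[N+]=[N-])O | intermediate
19 | (5S)-5-[(1R)-1,3-dibromopropyl]-5-methyl-1,4-dioxan-2-one | BrCC[C@@H](Br)[C@]1(C)COC(=O)CO1 | intermediate
20 | lithium enolate of 19 | [Li+].BrCC[C@@H](Br)[C@]1(C)COC([O-])=CO1 | intermediate (not isolated)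
21 | (5S)-5-[(1R)-1,3-dibromopropyl]-3,5-dimethyl-1,4-dioxan-2-one (both C3 epimers) | BrCC[C@@H](Br)[C@]1(C)COC(=O)C(C)O1 | intermediate
22 | potassium enolate of 21 | [K+].BrCC[C@@H](Br)[C@]1(C)COC([O-])=C(C)O1 | intermediate (not isolated)
23 | (1S,5S,6R)-6-bromo-1,5-dimethyl-3,9-dioxabicyclo[3.3.1]nonan-2-one | O=C3[C@]1(C)CC[C@@H](Br)[C@](C)(CO3)O1 | intermediate
24 | lithium (2S,5R,6S)-5-bromo-6-(hydroxymethyl)-2,6-dimethyloxane-2-carboxylate | [Li+].[O-]C(=O)[C@]1(C)CC[C@@H](Br)[C@](C)(CO)O1 | intermediate (not isolated)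
25 | methyl (2S,5R,6S)-5-bromo-6-(hydroxymethyl)-2,6-dimethyloxane-2-carboxylate | COC(=O)[C@]1(C)CC[C@@H](Br)[C@](C)(CO)O1 | intermediate
26 | methyl (2S,5R,6S)-5-bromo-6-formyl-2,6-dimethyloxane-2-carboxylate | COC(=O)[C@]1(C)CC[C@@H](Br)[C@](C)(C=O)O1 | intermediate
27 | {[(1R,2R,3R,4S)-1,3,4-trimethyl-7-oxabicyclo[2.2.1]heptan-2-yl]methylidene}(triphenyl)phosphorane | c1ccc(cc1)P(c1ccccc1)(c1ccccc1)=C[C@@H]1[C@@H](C)[C@]2(C)CC[C@@]1(C)O2 | intermediate (not isolated)
28 | methyl (2S,5R,6S)-5-bromo-2,6-dimethyl-6-{(Z)-2-[(1R,2R,3R,4S)-1,3,4-trimethyl-7-oxabicyclo[2.2.1]heptan-2-yl]ethenyl}oxane-2-carboxylate | COC(=O)[C@]1(C)CC[C@@H](Br)[C@](C)(/C=C\[C@@H]2[C@@H](C)[C@]3(C)CC[C@@]2(C)O3)O1 | intermediate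
29 | methyl (2S,5R,6S)-5-bromo-2,6-dimethyl-6-{2-[(1R,2R,3R,4S)-1,3,4-trimethyl-7-oxabicyclo[2.2.1]heptan-2-yl]ethyl}oxane-2-carboxylate | COC(=O)[C@]1(C)CC[C@@H](Br)[C@](C)(CC[C@@H]2[C@@H](C)[C@]3(C)CC[C@@]2(C)O3)O1 | intermediate
30 | (2S,5R,6S)-5-bromo-2,6-dimethyl-6-{2-[(1R,2R,3R,4S)-1,3,4-trimethyl-7-oxabicyclo[2.2.1]heptan-2-yl]ethyl}oxane-2-carbaldehyde | O=C[C@]1(C)CC[C@@H](Br)[C@](C)(CC[C@@H]2[C@@H](C)[C@]3(C)CC[C@@]2(C)O3)O1 | intermediate
31 | dactylopyranoid, (2S,3R,6S)-3-bromo-6-ethenyl-2,6-dimethyl-2-{2-[(1R,2R,3R,4S)-1,3,4-trimethyl-7-oxabicyclo[2.2.1]heptan-2-yl]ethyl}oxane | C=C[C@]1(C)CC[C@@H](Br)[C@](C)(CC[C@@H]2[C@@H](C)[C@]3(C)CC[C@@]2(C)O3)O1 | target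

**Step count and risks**

Total step count: 22. Longest linear sequence: 13 steps (13 → 31 through steps 10–22; the branch 1 → 12 → 31 through steps 1–9 and 19–22 is equally long).

Steps most likely to fail:

1. Step 16. The lactone enolate may fragment (loss of the ring alkoxide to a ketene) or acylate a second molecule before it closes the bridged ring, and the base may eliminate HBr from the arm. The fallback leaves the tether out of the C–C bond formation and uses lactonization only to sort the epimers; it sets out from 16 and returns at 23. Diol 16 is silylated at the primary hydroxyl (t-BuPh2SiCl, imidazole) to (2S,3R)-3,5-dibromo-1-[(tert-butyldiphenylsilyl)oxy]-2-methylpentan-2-ol F1. Rh2(OAc)4-catalysed O–H insertion of methyl 2-diazopropanoate into the tertiary hydroxyl should give the lactate ether methyl 2-{[(2S,3R)-3,5-dibromo-1-[(tert-butyldiphenylsilyl)oxy]-2-methylpentan-2-yl]oxy}propanoate F2. KN(SiMe3)2 should then close the oxane through the acyclic ester enolate to methyl (5R,6S)-5-bromo-6-{[(tert-butyldiphenylsilyl)oxy]methyl}-2,6-dimethyloxane-2-carboxylate F3, as both epimers at the ester-bearing carbon. Bu4NF frees the primary alcohol; only the epimer with the ester cis to CH2OH can lactonize, which gives 23, while the trans epimer methyl (2R,5R,6S)-5-bromo-6-(hydroxymethyl)-2,6-dimethyloxane-2-carboxylate F4 stays open and is separated.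

2. Step 19. Both partners are hindered, so ylide addition may be slow (as may the quaternization in step 9), and the basic ylide may instead eliminate HBr or trigger fragmentation of the β-bromo aldehyde. The fallback is a Julia–Kocienski olefination, which avoids the phosphonium salt; it sets out from 10 and returns at 29. Alcohol 10 is converted by Mitsunobu reaction with 1-phenyl-1H-tetrazole-5-thiol (PPh3, diisopropyl azodicarboxylate) into 1-phenyl-5-({[(1R,2R,3R,4S)-1,3,4-trimethyl-7-oxabicyclo[2.2.1]heptan-2-yl]methyl}sulfanyl)-1H-tetrazole F5. Oxidation (H2O2, (NH4)6Mo7O24) should give 1-phenyl-5-({[(1R,2R,3R,4S)-1,3,4-trimethyl-7-oxabicyclo[2.2.1]heptan-2-yl]methyl}sulfonyl)-1H-tetrazole F6. Its potassium anion (KN(SiMe3)2, −78 °C) is added to aldehyde 26 to give methyl (2S,5R,6S)-5-bromo-2,6-dimethyl-6-{(E)-2-[(1R,2R,3R,4S)-1,3,4-trimethyl-7-oxabicyclo[2.2.1]heptan-2-yl]ethenyl}oxane-2-carboxylate F7, which is hydrogenated under the conditions of step 20 to 29.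

3. Step 12. Bromide may enter at the tertiary epoxide carbon, or the Lewis acid may rearrange the trisubstituted epoxide. The fallback gives up chelate delivery for steric control; it sets out from 15 and returns at 16. The hydroxyl of 15 is silylated (t-BuMe2SiCl, imidazole) to {[(2S,3S)-3-(2-bromoethyl)-2-methyloxiran-2-yl]methoxy}(tert-butyl)dimethylsilane F8, so that no chelate can form. The soft bromide of Li2NiBr4 in THF should open the epoxide at the less substituted carbon to (2S,3R)-3,5-dibromo-1-[(tert-butyldimethylsilyl)oxy]-2-methylpentan-2-ol F9, and HF·pyridine (non-basic, so the bromohydrin does not reclose) gives 16.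

Further compounds
F1 | step 16 | (2S,3R)-3,5-dibromo-1-[(tert-butyldiphenylsilyl)oxy]-2-methylpentan-2-ol | BrCC[C@@H](Br)[C@](C)(CO[Si](c1ccccc1)(c1ccccc1)C(C)(C)C)O
F2 | step 16 | methyl 2-{[(2S,3R)-3,5-dibromo-1-[(tert-butyldiphenylsilyl)oxy]-2-methylpentan-2-yl]oxy}propanoate | BrCC[C@@H](Br)[C@](C)(CO[Si](c1ccccc1)(c1ccccc1)C(C)(C)C)OC(C)C(=O)OC
F3 | step 16 | methyl (5R,6S)-5-bromo-6-{[(tert-butyldiphenylsilyl)oxy]methyl}-2,6-dimethyloxane-2-carboxylate (both C2 epimers) | COC(=O)C1(C)CC[C@@H](Br)[C@](C)(CO[Si](c2ccccc2)(c2ccccc2)C(C)(C)C)O1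
F4 | step 16 | methyl (2R,5R,6S)-5-bromo-6-(hydroxymethyl)-2,6-dimethyloxane-2-carboxylate | COC(=O)[C@@]1(C)CC[C@@H](Br)[C@](C)(CO)O1
F5 | step 19 | 1-phenyl-5-({[(1R,2R,3R,4S)-1,3,4-trimethyl-7-oxabicyclo[2.2.1]heptan-2-yl]methyl}sulfanyl)-1H-tetrazole | c1ccc(cc1)-n1nnnc1SC[C@@H]1[C@@H](C)[C@]2(C)CC[C@@]1(C)O2
F6 | step 19 | 1-phenyl-5-({[(1R,2R,3R,4S)-1,3,4-trimethyl-7-oxabicyclo[2.2.1]heptan-2-yl]methyl}sulfonyl)-1H-tetrazole | O=S(=O)(C[C@@H]1[C@@H](C)[C@]2(C)CC[C@@]1(C)O2)c1nnnn1-c1ccccc1
F7 | step 19 | methyl (2S,5R,6S)-5-bromo-2,6-dimethyl-6-{(E)-2-[(1R,2R,3R,4S)-1,3,4-trimethyl-7-oxabicyclo[2.2.1]heptan-2-yl]ethenyl}oxane-2-carboxylate | COC(=O)[C@]1(C)CC[C@@H](Br)[C@](C)(/C=C/[C@@H]2[C@@H](C)[C@]3(C)CC[C@@]2(C)O3)O1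
F8 | step 12 | {[(2S,3S)-3-(2-bromoethyl)-2-methyloxiran-2-yl]methoxy}(tert-butyl)dimethylsilane | BrCC[C@@H]1O[C@@]1(C)CO[Si](C)(C)C(C)(C)C
F9 | step 12 | (2S,3R)-3,5-dibromo-1-[(tert-butyldimethylsilyl)oxy]-2-methylpentan-2-ol | BrCC[C@@H](Br)[C@](C)(CO[Si](C)(C)C(C)(C)C)O
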